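The data stem from a simulated flask from invented constants; the scatter is artificial.

How much G stands in this flask after 10 min, and how much of the D has gone by then?

the same everywhere: D 20 mM
- cedar: X 16 mM; run made earlier
- birch: X 36 mM; run made earlier
- flask: X 24.0 mM; time 10 min; volume of the second phase over the first 2.0

- cedar (time / min: G / %, D / %): 0.833: 0.3, 99.4; 2.50: 4.8, 95.2; 4.00: 8.7, 90.7; 6.00: 15.0, 85.7; 10.0: 24.0, 76.8; 12.0: 25.0, 71.1
- birch (time / min: G / %, D / %): 0.833: 1.1, 98.9; 2.50: 8.1, 90.6; 4.00: 18.3, 82.5; 6.00: 26.6, 72.9; 10.0: 39.4, 57.6; 12.0: 41.3, 52.8

(each reading ± 1 percentage point)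

- in the second phase: X; everything else is in the first
- charges count per volume of the first phase; a concentration in a rate is the amount of a species over the volume of its own phase; every rate counts per litre of the first phase
- the earlier runs hold the two phases in the same ratio of volumes as the flask asked about

1. how much G there is at 10 min, in percent of the D charged
2. part of the D charged that has reacted at 10 min

Start from the symmetric point. The flask's charge cX of 24.0 mM equals the geometric mean of the two earlier charges, 24.0 mM, so on a logarithmic scale of cX it stands halfway between cedar and birch. I therefore take the midpoint exposure rate, the geometric mean over cedar and birch of ln(D charged over D left) per minute at 10 min, 0.0382 min⁻¹. Over 10 min that puts the D reacted at 31.8%.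

Two chemists at the board accept this and part over G. The first holds a one-step view: G is simply the D lost, so it is 31.8% too. She points out that at 10.0 min cedar reads G 24.0% with D lost 23.2%, which shows no shortfall. The second looks at the last readings, at 12.0 min, where G trails the D lost by 3.9 percentage points in cedar and 5.9 points in birch, against a scatter of 1 point. He takes the geometric mean of G itself at 10 min, 30.8%.

The forecast stands with the second, at 30.5% of G and 32% reacted, reading the late gap as “slow loss of G”. The flask gives 30.1% of G and 31.9% reacted.

    J ⇌ X, rate k1*([J] - [X]/K1) per volume of the first phase (partition coefficient = 0.480, kL = 0.00380 s⁻¹)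
    J + G → Q (k = 0.0310 M⁻¹ s⁻¹)
    2 J → L (k = 0.110 M⁻¹ s⁻¹)
    D + J → G (k = 0.110 M⁻¹ s⁻¹)

At 10 min this flask's G is less than the D reacted, by 1.8 points, as the second view held, with Q at 1.77%. The one-step view keeps the start of this flask, where Q is 0% after 1.00 min. Now carry 0.0382 min⁻¹ to the same flask read at 25 min: it gives 61.5% reacted. That flask shows 51.9%, an exposure rate of 0.0293 min⁻¹, lower than the midpoint value, and its X stands at 12.0% of its charge.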